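The constant to carry comes from the fraction left: with 28.3% of the substrate remaining after 6.00 min in the south run, it is 0.210 /min, the substrate's loss constant, which is minus the natural log of the fraction left, divided by the time.

all flasks: substrate 1.3 M; free catalyst 3.9 mM
- south: coupling partner 1.3 M; run made earlier
- north-west: coupling partner 2 M; run made earlier
- flask: coupling partner 0.910 M

- south (time / min: product / %, substrate / %): 1.50: 3.7, 71.9; 3.00: 10.6, 53.0; 5.00: 20.3, 35.7; 6.00: 23.7, 28.3
- north-west (time / min: product / %, substrate / %): 1.50: 6.9, 72.3; 3.00: 15.4, 52.8; 5.00: 28.9, 34.5; 6.00: 33.8, 28.0

(each reading ± 0.5 percentage points)

1. apparent order in free catalyst when 5.0% of the substrate are converted (percent change of the rate of making product for one percent more free catalyst charged)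
2. apparent order in coupling partner when 5.0% of the substrate are converted (percent change of the rate of making product for one percent more coupling partner charged)

- what was read earlier has a scatter of 0.5 percentage points, one standard deviation
- no earlier run changes the charge of free catalyst; that part of a forecast is a guess

1. The north-west run, with more coupling partner, tests this pseudo-first-order constant. It gives 35.0% of the substrate left after 5.00 min, and the reading is 34.5%, a difference of the size of the scatter. The flask has the same substrate and free catalyst charges, so this reckoning gives it the same constant, although its partner charge lies below both runs.

2. First rung: by this reckoning the flask reaches 5.0% conversion at 0.244 min, earlier than the first reading at 1.50 min. The orders asked for therefore belong to a moment that no reading covers.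

3. Next rung: by the same constant, the fraction of substrate left in the flask halves every 3.29 min.

4. Last rung: in the south run, the gap between substrate lost and product reads 44.0% after 5.00 min. Product then gains 3.4 percentage points in the next minute, so product draws on the gap at about 0.0773 /min, a smaller constant than the substrate's. In that minute the substrate of the south run falls by 7.4 points, more than product gains, so the gap there grows to 48.0%, and it is the thing to watch. Partner acts on this rung: at equal substrate, product after 6.00 min reads 33.8% in the north-west run against 23.7% in the south run.

The forecast gives an order in free catalyst of 0.5, between 0 and 1.05, and an order in coupling partner of 0.99, between 0.9 and 1.05, saying “Catalyst order is a guess.”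

The flask gives an order in free catalyst of 0.73 and an order in coupling partner of 0.97. It reaches 5.0% conversion at 0.234 min, against the 0.244 min reckoned, and after 8.00 min it holds 18.9% of its substrate, against 18.6% by the loss constant.

    substrate + free catalyst → free catalyst + open intermediate (k = 1.91 /M/s)
    coupling partner + catalyst intermediate → free catalyst + product (k = 7.48 /M/s)
    coupling partner ⇌ dormant form (K = 1.47, k = 0.00761 /s)
    free catalyst + open intermediate ⇌ catalyst intermediate (K = 0.310 /M, k = 209 /M/s)
    2 free catalyst ⇌ resting dimer, settled at all times (K = 270 /M)

After 0.800 min, the earliest state on hand, the flask holds 48.2% of its catalyst free and 48.9% as resting dimer. With that association taken out of the flask, the order in free catalyst goes from 0.73 to 1.0.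

The runs are calculated for substances that don't exist, noise included.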